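At 120 s the north-east run holds 8.5% of product, while 34.8% of the substrate has gone, so 26.3% stands between the two. We want to know what the flasks below give at their end time.

| setting | north-east | green | red | teal | blue | ochre |
|---|---|---|---|---|---|---|
| substrate | 0.080 M | 0.12 M | 0.12 M | 0.12 M | 0.12 M | 0.12 M |
| reagent | 0.050 M | 0.0500 M | 0.0800 M | 0.120 M | 0.200 M | 0.250 M |
| remark | run made earlier |  |  |  |  |  |
| time |  | 5.0 min | 5.0 min | 5.0 min | 5.0 min | 5.0 min |

- north-east (time / s: product / %, substrate / %): 12.0: 0.3, 94.1; 40.0: 2.0, 87.3; 60.0: 1.9, 80.1; 120: 8.5, 65.2

(standard deviation of a reading: 0.5 percentage points)

- candidate steps: substrate -> intermediate A; reagent + intermediate A -> intermediate B; intermediate A -> product; intermediate B <-> intermediate C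
- "hardly changes" means that all values lie within two and a half points (for a concentration: within two and a half percent of the largest)

1. amount of product at the end, in percent of the substrate charged for green, red, teal, blue, ochre, in this order
2. the shape of the row from first to last (falls, then rises / hardly changes / falls all the way / rises all the way / rises, then falls)

We reckon in rungs of time. In the candidate steps substrate falls by itself, without reagent, so the north-east run gives a clock for the flasks at 0.12 M: a reading of 0.00356 s⁻¹, a half-life of 3.24 min. The next rung is the passage of intermediate A into product. If we count the whole store as intermediate A, and let it rise evenly from nothing, its mean over those 120 s is half of the store. Product divided by that mean and the time gives a reading of 0.00539 s⁻¹, a half-life of 2.14 min. This is quicker than the substrate clock, yet it rests on one reading with its scatter of 0.5 percentage points.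

Both half-lives are shorter than the run of 5.0 min, and with the substrate clock we expect 34.3% of the substrate to be left at the end.

Capture by reagent we treat as a correction to this two-step chain. The large part is the free yield, the product at the end time if reagent captured nothing: 37.4%. The correction is the split of intermediate A between its two ways out, a selectivity factor. The north-east run holds one reagent level, and we take no number for that split from it, so we commit to a row that starts somewhat under the free yield and falls as reagent rises.

The forecast gives 24%, 15%, 9.8%, 5.5% and 4.3%, a row that falls all the way, starting well below our free yield, on the ground that “More reagent means less product throughout.”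

The flasks give 31.6%, 29.0%, 25.9%, 21.2% and 19.0%: the row falls all the way.

    substrate → intermediate A (k = 0.00361 s⁻¹)
    reagent + intermediate A → intermediate B (k = 0.0439 M⁻¹ s⁻¹)
    intermediate A → product (k = 0.00519 s⁻¹)
    intermediate B ⇌ intermediate C (K = 1.90, k = 0.00741 s⁻¹)

With the capture of intermediate A by reagent taken away, the change from green to ochre goes from −13 points to 0 points. Counted from the free yield of 37.4%, green is short by 5.8 points. Ochre, with 5.00 times the reagent of green, is short by 18 points.

The data come from a simulation for an exercise.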